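- Take the constants first: volume and temperature hold still, so read each fall in [starting material] as a plain count of what has reacted.

| flask | starting material | coupling partner | free catalyst | product | time |
|---|---|---|---|---|---|
| south-west | 0.400 M | 0.320 M | 0.0400 M |  |  |
| north | 0.160 M | 0.0800 M | 0.0400 M |  |  |
| south-east | 0.400 M | 0.320 M | 0.0400 M | 0.200 M |  |
| east | 0.400 M | 0.320 M | 0.0800 M |  |  |
| north-west | 1.00 M | 0.320 M | 0.0400 M |  | 9.1 min |

| run | time / min | [starting material] / M |
|---|---|---|
| south-west run | 1.3 | 0.3510 |
| south-west run | 2.6 | 0.3045 |
| south-west run | 3.9 | 0.2606 |
| south-west run | 5.2 | 0.2194 |
| south-west run | 6.5 | 0.1877 |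
| south-west run | 7.8 | 0.1595 |
| south-west run | 9.1 | 0.1377 |
| north run | 1.3 | 0.1372 |
| north run | 2.6 | 0.1169 |
| north run | 3.9 | 0.0999 |
| north run | 5.2 | 0.0837 |
| north run | 6.5 | 0.0746 |
| north run | 7.8 | 0.0682 |
| north run | 9.1 | 0.0624 |
| south-east run | 1.3 | 0.3542 |
| south-east run | 2.6 | 0.3007 |
| south-east run | 3.9 | 0.2626 |
| south-east run | 5.2 | 0.2194 |
| south-east run | 6.5 | 0.1877 |
| south-east run | 7.8 | 0.1619 |
| south-east run | 9.1 | 0.1381 |
| east run | 1.3 | 0.3088 |
| east run | 2.6 | 0.2213 |
| east run | 3.9 | 0.1612 |
| east run | 5.2 | 0.1182 |
| east run | 6.5 | 0.0791 |
| east run | 7.8 | 0.0582 |
| east run | 9.1 | 0.0436 |

(standard deviation of a reading: 0.002 M)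

- Overall: starting material + coupling partner -> product, with free catalyst as catalyst.
- Constant volume, constant temperature.
- The analysis sees a species whether free or bound.
- "The second partner" is coupling partner.
- An order is taken over about fifteen percent of the charge, up and down.

- apparent order in [free catalyst] of the starting rate, round the charge of the south-west run (the rate where two percent of its starting material have turned into product)
- the north run starts with 0.240 M less of starting material and of coupling partner than the south-west run, and with no product. Compared where both hold the same amount of starting material, once fifteen percent of what the north run was charged with has turned into product, is the north run faster, slower or alike (within a tenth)?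
- starting material in the north-west run at 9.1 min, as a share of the starting material charged

- Apply the bench rule to the north-west run: the limiting reagent caps the loss of the other partner. The coupling partner is the limiting reagent there, with less charged than of starting material, so the rule stops [starting material] at 68.0% of its charge.
- Test that rule on the earlier runs. At 9.1 min the north run reads 0.0624 M, which is 0.0176 M below its charge minus its partner charge. The east run reads 0.0436 M, which is 0.0364 M below the same line. Both gaps are larger than the scatter of 0.002 M.
- Divide each gap by the free catalyst charge of its run. The north run gives 0.440 and the east run gives 0.455. Read this as a loss that scales with the catalyst charge.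
- Find the border of the rule with the ratio of catalyst charge to partner charge. The ratio is 0.500 in the north run and 0.125 in the north-west run, so expect a smaller error in the north-west run.
- Define the reach as the partner charge plus one turn of the catalyst charge, the most starting material I let a flask lose: 0.360 M in the north-west run. My floor there is 64.0%.
- Now ask how far the north-west run gets by 9.1 min. Count the whole partner charge as turned, which is my guess, and add the mean catalyst fraction read above, 0.448. My reckoning gives 66.2%.
- The forecast says 58%, range 48% to 68%, which differs from mine and lies lower than my floor. It gives an order of 0.97, range 0.85 to 1.1, and calls the north run alike. On the excess it says: “Loss beyond its charge in north and east implies a slower side path.”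
- The simulation gives 66.6% for the north-west run, an order of 0.59 for the south-west charge, and alike for the north run.

    active catalyst + starting material → loaded catalyst + by-product (6.120 M⁻¹ min⁻¹)
    loaded catalyst + coupling partner → product + active catalyst (15.42 M⁻¹ min⁻¹)
    2 coupling partner ⇌ idle reagent dimer, settled at all times (5.260 M⁻¹)
    free catalyst → active catalyst (2.358 min⁻¹)

- The slowness of the conversion of free catalyst into active catalyst makes no difference to the north-west share. That share means a loss of 0.334 M, more than the partner charge and less than the reach, at 92.8% of it. Turn to the north run, whose reach is 0.120 M. Its loss by 9.1 min reads 0.0976 M, less than that reach, at 81.3% of it.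

The earlier runs and the new flask were computed with constants of no real substance, noise included.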